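- The ratio of target to side product is another way of writing the share asked for; summer and midnight differ in how their reagent goes in.

in all of them: substrate 0.17 M; initiator 1.7 mM
- alpha: reagent 0.24 M (in portions, 2); transfer agent 0.017 M; run made earlier; portions every 2.0 min
- eta: reagent 0.37 M (in portions, 2); transfer agent 0.017 M; run made earlier; portions every 2.0 min
- summer: reagent 0.170 M; transfer agent 0.0170 M; everything together at the start; time 6.0 min
- midnight: reagent 0.170 M (in portions, 2); transfer agent 0.0170 M; the portions of reagent follow each other after 2.0 min, the first at the start; time 6.0 min

| run | time / min | target / % | side product / % |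
|---|---|---|---|
| alpha | 0.250 | 0 | 0 |
| alpha | 0.667 | 1.6 | 0 |
| alpha | 1.33 | 1.8 | 1.1 |
| alpha | 2.00 | 1.6 | 1.0 |
| alpha | 3.00 | 4.0 | 1.7 |
| alpha | 4.00 | 4.0 | 0.8 |
| eta | 0.250 | 0.3 | 0.3 |
| eta | 0.500 | 1.4 | 0.7 |
| eta | 0.833 | 0.9 | 0.4 |
| eta | 1.33 | 3.7 | 1.7 |
| eta | 2.00 | 3.2 | 0.6 |
| eta | 4.00 | 6.2 | 2.7 |

(readings scatter by 0.5 percentage points)

- the earlier runs were read with a standard deviation of 0.5 percentage points

1. the flask that ends with the higher share of target in all that became target or side product, or "neither" when 2 percentage points or less lies between them (summer / midnight / neither)
2. share of target in all that became target or side product, summer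
3. share of target in all that became target or side product, midnight

- Before its second portion, alpha reads 1.62 target per side product over its readings at 1.33 min and 2.00 min, with 0.120 M of reagent in. Eta reads 3.00 at 1.33 min and 2.00 min, with 0.185 M.
- Divided by reagent per transfer agent, these readings give 0.229 for alpha and 0.276 for eta.
- Their mean, 0.253, is carried on as the split factor: target per side product, divided by reagent per transfer agent standing. It is the usual selectivity factor, here a reading with scatter.
- Summer has its whole charge in from the start, so the reckoning here gives 2.53 target per side product, a share of 71.6%.
- For midnight the same reckoning gives 1.26 for the stretch before its second portion and 2.53 for the stretch after it. The weight of each stretch is borrowed from alpha, charged with the same transfer agent and initiator: its side product readings at 1.33 min and 2.00 min come to 84.0% of those at 3.00 min and 4.00 min. That gives 59.4%.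
- The weak link is that weight: alpha's late side readings differ by 0.9 points against a scatter of 0.5 points. Pooled with eta, the weight becomes 55.7%, the ratio 1.82, and midnight 64.6%. This reckoning commits to midnight below summer, by 7.0 points.
- The forecast differs: 71% for summer, 72% for midnight, and neither as the answer, on its reading of “parallel paths of nearly the same order in reagent”.
- The simulation gives 73.0% for summer and 65.7% for midnight, so the higher flask is summer.

    substrate + initiating radical → capped initiator + first chain carrier (k = 1.30 × 10⁵ /M/s)
    transfer agent + first chain carrier → side product + idle radical (kL = 32000 /M/s)
    reagent + first chain carrier ⇌ target + second chain carrier (K = 0.510, k = 8600 /M/s)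
    initiator → 2 initiating radical (k = 0.00770 /s)
    substrate + second chain carrier → released group + first chain carrier (k = 6200 /M/s)
    2 first chain carrier → ended chains (k = 5.60 × 10⁷ /M/s)
    2 idle radical → ended radicals (k = 4.00 × 10⁷ /M/s)

- In summer at 1.38 min, first chain carrier is made about as fast as it is used, a ratio of 1.00, and reagent takes it 2.9 times as fast as transfer agent does (forward step alone); at 6.00 min that figure is 3.1. Midnight, just before its last addition, holds 0.0822 M of reagent and 0.0150 M of transfer agent, for which the split factor gives 1.39 target per side product; the flask then stands at 1.38.
- A neighbour, summer with 0.029 M of transfer agent, gets 1.48 from the split factor, a share of 59.7%; computed, it ends at 61.2%.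

The readings are simulated from invented constants.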